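The rate constants are made up; the result is computed.

If the binding of X to G was over in a much shorter time than the passing of X.G on to J, the rate-limiting step, then I could reckon this flask as that binding plus a slow leak.

    X + G ⇌ X.G (K1 = 0.13 /M, k1 = 0.0714 /M/min)
    X.G ⇌ J + D (K2 = 0.898 M, k2 = 0.00470 /min)
    G + D ⇌ G.D, settled at all times (K3 = 0.495 /M)
    Q + D → Q.D (k4 = 0.0125 /M/min)

X 1.0 M; G 2.00 equiv; Q 0.500 equiv; time 4.0 h

1. part of the X that has reacted at 4.0 h
2. share of the unused G that is free and not bound as G.D, at 4.0 h

- D is meant together with its G.D
- run time (flask): 4.0 h

I began with G as charged, where a value of 0.26 for K1 times G put 20.6% of the X into X.G. The bound G had to come off the charge, so I corrected once and had the held share, the part of the charged X standing as X.G once the binding has balanced, 18.9%. X and X.G together then drained in a pseudo-first-order way at k2 times the held share, 8.89 × 10⁻⁴ /min, which left 80.8% of that pool at 4.0 h. Free X was the unheld part of it, so my c was 34.5%.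

Then I turned the settings by hand. More G raised the held share and, with it, the leak. More X at the same equivalents carried G up with it, so it worked the same way. Time entered by the leak and not by the held share. Q met D and stood nowhere in my reckoning, so by hand it moved nothing. I held the share constant although G was being spent, so I expected my c to stand high, and this reckoning gave no figure for fr.

The forecast gave 32.3% for c and 96.7% for fr, on these grounds: “G is used up in forming J, because it is carried through X.G”.

The simulation of this flask gave 32.1% for c and 96.8% for fr, so the forecast held and my c stood 2.4 percentage points above the result. X.G in this flask stood at 18.4% of the X charged at 0.400 h, against my held share of 18.9%. Each setting, moved singly by the same factor up or down, shifted c at most as follows: G (6.4 points), then X (5.2 points), then time (3.2 points), then Q (0.078 points). For the neighbour flask with 1.20 equiv of G, the same reckoning gave a held share of 13.5% before correction and 12.2% after it, hence c of 23.4%. That flask gave 21.6%.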